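## Structural features

The target is a 2,3-dihydrobenzofuran in which a benzene ring (ring A, C3a to C7a) is fused to a dihydrofuran (ring B: O1, C2, C3) across the C3a–C7a bond. Ring A carries a free hydroxyl at C4 and a formyl group at C6; C2 carries a 4-hydroxyphenyl group and C3 a 3,5-dihydroxyphenyl group. C2 and C3 are neighbouring stereocentres, both S, with the two aryl groups trans, and neither has a nearby functional group that could serve as a handle for stereocontrol. The fragile elements are the four free phenols (easily oxidised), the aldehyde, and the benzylic C2–O1 bond, which can ionise towards a para-quinone methide under acid or base and which also forbids a late hydrogenolysis. The real difficulty is the C3–C3a bond: C3a lies between the oxygen-bearing carbons C4 and C7a, the most hindered position of a resorcinol and one that electrophilic substitution avoids, and it must be joined to a stereogenic diarylmethine carbon in one absolute sense. The feature exploited is this oxygen pattern itself: O–C4–C3a–C7a–O is a 1,3-dioxygenated three-carbon unit, so ring A is the aromatised form of a cyclohexane-1,3-dione whose central carbon is C3a and whose 5-substituent becomes the C6 formyl group. In that dearomatised form C3a can be a carbenoid carbon and either carbonyl oxygen can become O1, so the hindered bond and ring B arise together from an E-stilbene.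

## Logic of the disconnections

12 ⇒ 11. Three phenolic O–H bonds on the C2 and C3 aryl groups are traced back to O–CH2Ph bonds. Free phenols would not survive a carbenoid, an amide base, a hydride or an oxidant, so the oxygens are carried as benzyl ethers. The cut gains no skeletal simplicity but makes every earlier step possible. The forward demand is a cleavage that does not ionise C2–O1, spares the aldehyde and does not use hydrogen.

11 ⇒ 10 ⇒ 9. No skeletal bond is cut; the formyl group at C6 is taken back through the primary alcohol 10 to the ester 9. An ester is what the ring A building block carries, and it tolerates carbenoid and enolate chemistry where an aldehyde would not. The forward demand is a reduction that works beside a free phenol and an oxidation that stops at the aldehyde and leaves that phenol alone.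

9 ⇒ 5. Two hydrogens are added back at C5 and C6, so that aromatic ring A becomes a 4-oxo-cyclohexene whose C3a=C7a bond is a vinylogous ester. This reveals the 1,3-dicarbonyl pattern and turns the inaccessible arene carbon C3a into the central carbon of a dione. The C6 stereocentre that appears is of no consequence. The forward demand is a dehydrogenation confined to ring A that does not touch C2–H or C3–H.

5 ⇒ 2 + 4. The bonds C3–C3a and O1–C2 are cut. They are the two bonds that join the halves of the molecule, and cutting them removes ring B and both stereocentres at once, leaving two achiral partners, one of them a symmetrical dione derivative. The forward step must choose the right alkene carbon for C–C bond formation, the right alkene face, and must translate E geometry into the trans relationship.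

4 ⇒ 3. The C=N bond at the central dione carbon is cut, which corresponds to diazo transfer to an acidic methylene. 3 is a commercial bulk chemical. The forward demand is only a mild base that leaves the ester alone.

2 ⇒ 1. The three O–CH2Ph bonds are cut. 1 is a cheap natural product that already has the E alkene and all three oxygens in place. The forward demand is exhaustive O-alkylation without C-alkylation of the resorcinol ring.

## Other disconnections considered

Alternative 1: The cut is C2–C3 together with O1–C2, so that C2 and its aryl group arrive as a one-carbon ylide unit. In the forward sense, base would expel sulfinate from methyl 4-{[3,5-bis(benzyloxy)phenyl](4-methylbenzenesulfonyl)methyl}-3,5-dihydroxybenzoate A2 to give an ortho-quinone methide. The ylide from a chiral sulfonium salt such as (2S,5S)-1-{[4-(benzyloxy)phenyl]methyl}-2,5-dimethylthiolan-1-ium tetrafluoroborate A3 would add at C3, and the phenoxide would displace the sulfide at C2 to give methyl (2S,3S)-2-[4-(benzyloxy)phenyl]-3-[3,5-bis(benzyloxy)phenyl]-4-hydroxy-2,3-dihydrobenzofuran-6-carboxylate A1.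
- In its favour: ring A is aromatic throughout, and A1 is the methyl ester counterpart of 9, so no aromatisation is needed. On this point it is better than the chosen plan.
- Also in its favour: sulfur-ylide (4+1) annulations of quinone methides are an established reaction class with asymmetric variants, and the anti-betaine/inversion sequence gives trans products. Its stereochemical basis is therefore better documented than that of step 3.
- Against it: the C3–C3a bond must already exist in A2, whose benzylic carbon sits between two hydroxyls. Building it by condensation on the dihydroxy ester meets exactly the regiochemical problem (attack at the less hindered positions) that the chosen plan avoids.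
- Against it: the chiral sulfide is stoichiometric, and a semi-stabilised, electron-rich benzylic ylide adds less reversibly than ester-stabilised ylides, so trans/cis and enantiomeric purity are less secure.
- Step economy: three steps follow the key step instead of four, but A2 and A3 together need about five steps where 2 and 4 need two. Overall it is somewhat longer.

Alternative 2: The cut is C3–C3a, made by a 1,2-shift of the ring A carbon, which is a retrosynthetic ring expansion to the flavanone (2S)-5-(benzyloxy)-2-[4-(benzyloxy)phenyl]-7-{[tri(propan-2-yl)silyl]oxymethyl}-2,3-dihydro-4H-chromen-4-one A5. In the forward sense PhI(OAc)2 with acid and trimethyl orthoformate would make ring A migrate from the carbonyl carbon to the methylene carbon and give methyl (2S,3S)-4-(benzyloxy)-2-[4-(benzyloxy)phenyl]-6-[(triisopropylsilyloxy)methyl]-2,3-dihydrobenzofuran-3-carboxylate A4.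
- In its favour: the hindered C3–C3a bond forms intramolecularly by migration, which is as automatic as in the chosen plan (equal on this point).
- Also in its favour: the absolute configuration would come from established asymmetric flavanone syntheses and a stereospecific rearrangement (better grounded than step 3), and ring A is aromatic with its C6 carbon one oxidation from the aldehyde (better).
- Against it: A4 carries an ester at C3 where the target has the 3,5-dihydroxyphenyl group. A decarboxylative aryl coupling would have to follow, which passes through a trigonal C3 and must re-establish that centre by substrate control, at a cost of about three steps.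
- Against it: the 4-benzyloxyphenyl group at C2 is itself a good migrating group, so the competing 2,3-aryl shift to isoflavone-type products is a real threat, and flavanones can racemise by ring opening under acid.
- Step economy: clearly worse, roughly twelve steps or more.

Alternative 3: The cuts are C7a–O1 and C3–C3a: ring A arrives as an aryne from 3-(benzyloxy)-5-(dimethoxymethyl)-2-(trimethylsilyl)phenyl trifluoromethanesulfonate A7, and O1, C2 and C3 come from the epoxide 4-[(2R,3R)-3-[3,5-bis(benzyloxy)phenyl]oxiran-2-yl]phenyl trifluoromethanesulfonate A8. Fluoride would generate the aryne, the epoxide oxygen would add at C7a, and the aryl anion at C3a would capture C3 as C3–O breaks, giving (2S,3S)-4-(benzyloxy)-3-[3,5-bis(benzyloxy)phenyl]-6-(dimethoxymethyl)-2-[4-(triflyloxy)phenyl]-2,3-dihydrobenzofuran A6.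
- In its favour: it is highly convergent, and A6 is aromatic with the formyl carbon already at the right oxidation level, so only deprotections remain (better in redox economy).
- Also in its favour: the polarisation of an alkoxy-aryne places the new C–C bond next to the oxygenated carbon as automatically as the dione does (equal), and C2 never breaks its C–O bond, so an enantiopure epoxide should pass its configuration on.
- Against it: C3–O heterolysis is required at a benzylic carbon with only meta oxygens, which is electronically unfavourable. The triflate on the other ring is needed solely to suppress the wrong cleavage and must later be removed separately.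
- Against it: the configuration at C3 depends on front-side delivery or on ion-pair collapse and is not assured, the oxonium stage can divert into carbonyl-forming rearrangement or elimination, and insertion into diaryl epoxides has little precedent.
- Step economy: worse; A7 and A8 need about five and four steps, for roughly twelve in total.

Key step: step 3

Remarks on the chemistry (assumptions):
- The descriptors were re-derived from the target string: C2 is S, C3 is S and the aryl groups are trans. The key-step partners and product agree with this, so no structure is altered apart from the points below.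
- The ester alkyl group is a spectator. Ethyl replaces methyl so that commercial 3 can be used directly. A preparation from 3,5-dihydroxybenzoic acid would cost two more steps, and its acid-catalysed esterification would also convert the dione into its enol ether.
- The stilbene is taken from commercial (E)-resveratrol in one step; benzyl ethers are kept because a para-alkoxy group gives the strongest support to the C2 cation.
- The sense of induction of the chiral catalyst with a symmetric carbenoid cannot be predicted with confidence. The catalyst enantiomer that favours the (2S,3S) series is chosen by trial.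

## Route

Step 1
Reactants: 1 (E)-resveratrol, 5-[(E)-2-(4-hydroxyphenyl)ethenyl]benzene-1,3-diol
Product: 2 (E)-1-(benzyloxy)-4-{2-[3,5-bis(benzyloxy)phenyl]ethenyl}benzene
Conditions: BnBr (3.6 equiv), K2CO3 (4.5 equiv), DMF, 23 → 60 °C
Reagents that add atoms: benzyl bromide, BrCc1ccccc1
Why: Williamson ether synthesis; the three phenoxides are O-alkylated by the reactive benzylic bromide, and the E alkene of 1 is carried through untouched.

Step 2
Reactants: 3 ethyl 3,5-dioxocyclohexane-1-carboxylate
Product: 4 ethyl 4-diazo-3,5-dioxocyclohexane-1-carboxylate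
Conditions: 4-AcNHC6H4SO2N3 (1.1 equiv), Et3N (1.5 equiv), MeCN, 0 → 23 °C
Reagents that add atoms: 4-acetamidobenzenesulfonyl azide, CC(=O)Nc1ccc(cc1)S(=O)(=O)N=[N+]=[N-]
Why: Regitz diazo transfer; the acidic dione is deprotonated by the amine, its central carbon attacks the terminal azide nitrogen and the adduct fragments to the diazo dione and the sulfonamide, leaving the ester untouched.

Step 3
Reactants: 4 ethyl 4-diazo-3,5-dioxocyclohexane-1-carboxylate; 2 (E)-1-(benzyloxy)-4-{2-[3,5-bis(benzyloxy)phenyl]ethenyl}benzene
Product: 5 ethyl (2S,3S)-2-[4-(benzyloxy)phenyl]-3-[3,5-bis(benzyloxy)phenyl]-4-oxo-2,3,4,5,6,7-hexahydro-1-benzofuran-6-carboxylate (both C6 epimers)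
Conditions: Rh2(PTTL)4 (dirhodium tetrakis[N-phthaloyl-tert-leucinate], 2 mol %, whichever enantiomer delivers the 2S,3S product), 4 (1.5 equiv) added over 6 h, PhCF3, 4 Å MS, 0 → 23 °C
Reagents that add atoms: none
Why: Proposed new method: loss of N2 from 4 at the divalent rhodium centre gives an electrophilic acceptor/acceptor carbenoid whose carbene carbon (future C3a) is attacked by the alkene carbon of 2 bearing the 3,5-bis(benzyloxy)phenyl group, because only then does the developing positive charge sit on the carbon (future C2) conjugated with the para-benzyloxy donor. The closest known reaction type is the dirhodium-catalysed formal (3+2) cycloaddition of cyclic 2-diazo-1,3-diones with styrenes and enol ethers to fused dihydrofurans; what is new is a 1,2-diaryl alkene combined with high enantiocontrol. Ring B then closes by 5-exo-trig attack of an enolate oxygen on the quinone-methide-like benzylic cation, forming O1–C2; the two carbonyl oxygens are equivalent for this purpose, so the dione side poses no regiochemical question and the only consequence is the pair of C6 epimers. C3 is created in the C3–C3a bond-forming event, and its configuration is decided by which alkene face the chiral pocket of the four phthalimido tert-leucinate ligands admits to the carbenoid. C2 is created in the ring closure and is set relative to C3: closure from the extended conformation inherited from the E alkene, before rotation about C2–C3, places the aryl groups trans, which is also the less strained arrangement. The step needs chemoselectivity for the alkene over the electron-rich arenes and benzylic C–H bonds (secured by the high nucleophilicity of the alkene terminus remote from the para-alkoxyaryl group), regioselectivity (secured by para- versus meta-oxygen substitution of the two aryl groups) and enantioselectivity (catalyst only). Slow addition of 4 keeps the carbenoid concentration low and suppresses carbene dimerisation.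

Step 4
Reactants: 5 ethyl (2S,3S)-2-[4-(benzyloxy)phenyl]-3-[3,5-bis(benzyloxy)phenyl]-4-oxo-2,3,4,5,6,7-hexahydro-1-benzofuran-6-carboxylate
Product: 9 ethyl (2S,3S)-2-[4-(benzyloxy)phenyl]-3-[3,5-bis(benzyloxy)phenyl]-4-hydroxy-2,3-dihydro-1-benzofuran-6-carboxylate, via C5 phenylselenide 6 (not isolated), via selenoxide 7 (not isolated), via cyclohexadienone tautomer 8 (not isolated)
Conditions: LiN(i-Pr)2 (1.3 equiv), THF, −78 °C; PhSeBr (1.3 equiv), −78 °C; then H2O2 (30% aq.), pyridine, CH2Cl2, 0 → 23 °C
Reagents that add atoms: none
Why: α-Selenenylation of a lithium enolate followed by selenoxide syn-elimination, the standard cyclohexenone-to-phenol aromatisation: kinetic deprotonation of the vinylogous ester at C5 and capture by PhSeBr give 6, oxidation gives 7, syn-elimination towards C6–H gives 8, and 8 tautomerises to the phenol. Selenenylation at C6 instead would converge on the same phenol, the C6 stereocentre is erased, and C2 and C3 carry no acidic or oxidisable function under these conditions.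

Step 5
Reactants: 9 ethyl (2S,3S)-2-[4-(benzyloxy)phenyl]-3-[3,5-bis(benzyloxy)phenyl]-4-hydroxy-2,3-dihydro-1-benzofuran-6-carboxylate
Product: 10 (2S,3S)-2-[4-(benzyloxy)phenyl]-3-[3,5-bis(benzyloxy)phenyl]-6-(hydroxymethyl)-2,3-dihydro-1-benzofuran-4-ol
Conditions: i-Bu2AlH (4.0 equiv), CH2Cl2, −78 → 0 °C; aq. potassium sodium tartrate
Reagents that add atoms: none
Why: Ester reduction by an aluminium hydride; the phenol consumes one equivalent as an inert aluminium phenoxide and the excess reduces the ethyl ester to the benzylic alcohol, while benzyl ethers and ring B are not affected.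

Step 6
Reactants: 10 (2S,3S)-2-[4-(benzyloxy)phenyl]-3-[3,5-bis(benzyloxy)phenyl]-6-(hydroxymethyl)-2,3-dihydro-1-benzofuran-4-ol
Product: 11 (2S,3S)-2-[4-(benzyloxy)phenyl]-3-[3,5-bis(benzyloxy)phenyl]-4-hydroxy-2,3-dihydro-1-benzofuran-6-carbaldehyde
Conditions: MnO2 (activated, 15 equiv), CH2Cl2, 23 °C
Reagents that add atoms: none
Why: MnO2 oxidation of a benzylic alcohol stops at the aldehyde; once the formyl group is in place ring A is deactivated, which protects the free phenol against phenoxyl-type oxidation.

Step 7
Reactants: 11 (2S,3S)-2-[4-(benzyloxy)phenyl]-3-[3,5-bis(benzyloxy)phenyl]-4-hydroxy-2,3-dihydro-1-benzofuran-6-carbaldehyde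
Product: 12 (2S,3S)-3-(3,5-dihydroxyphenyl)-4-hydroxy-2-(4-hydroxyphenyl)-2,3-dihydro-1-benzofuran-6-carbaldehyde
Conditions: BCl3 (8 equiv), C6HMe5 (12 equiv), CH2Cl2, −78 °C; MeOH, −78 → 23 °C
Reagents that add atoms: none
Why: Lewis-acid debenzylation with a cation scavenger; BCl3 activates each aryl benzyl ether and the benzyl cation is transferred to pentamethylbenzene by Friedel–Crafts capture, so it cannot alkylate the electron-rich rings. At −78 °C the aldehyde and the C2–O1 bond should survive, and no bond at C2 or C3 is broken.

## Compound list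

1 | (E)-resveratrol, 5-[(E)-2-(4-hydroxyphenyl)ethenyl]benzene-1,3-diol | Oc1ccc(/C=C/c2cc(O)cc(O)c2)cc1 | starting material
2 | (E)-1-(benzyloxy)-4-{2-[3,5-bis(benzyloxy)phenyl]ethenyl}benzene | O(Cc1ccccc1)c1ccc(/C=C/c2cc(OCc3ccccc3)cc(OCc3ccccc3)c2)cc1 | intermediate
3 | ethyl 3,5-dioxocyclohexane-1-carboxylate | CCOC(=O)C1CC(=O)CC(=O)C1 | starting material
4 | ethyl 4-diazo-3,5-dioxocyclohexane-1-carboxylate | CCOC(=O)C1CC(=O)C(=[N+]=[N-])C(=O)C1 | intermediate
5 | ethyl (2S,3S)-2-[4-(benzyloxy)phenyl]-3-[3,5-bis(benzyloxy)phenyl]-4-oxo-2,3,4,5,6,7-hexahydro-1-benzofuran-6-carboxylate (both C6 epimers) | CCOC(=O)C1CC(=O)C2=C(C1)O[C@H](c1ccc(OCc3ccccc3)cc1)[C@H]2c1cc(OCc2ccccc2)cc(OCc2ccccc2)c1 | intermediate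
6 | ethyl (2S,3S)-2-[4-(benzyloxy)phenyl]-3-[3,5-bis(benzyloxy)phenyl]-4-oxo-5-(phenylselanyl)-2,3,4,5,6,7-hexahydro-1-benzofuran-6-carboxylate (C5/C6 diastereomers) | CCOC(=O)C1C([Se]c3ccccc3)C(=O)C2=C(C1)O[C@H](c1ccc(OCc3ccccc3)cc1)[C@H]2c1cc(OCc2ccccc2)cc(OCc2ccccc2)c1 | intermediate
7 | ethyl (2S,3S)-2-[4-(benzyloxy)phenyl]-3-[3,5-bis(benzyloxy)phenyl]-4-oxo-5-(phenylseleninyl)-2,3,4,5,6,7-hexahydro-1-benzofuran-6-carboxylate | CCOC(=O)C1C([Se](=O)c3ccccc3)C(=O)C2=C(C1)O[C@H](c1ccc(OCc3ccccc3)cc1)[C@H]2c1cc(OCc2ccccc2)cc(OCc2ccccc2)c1 | intermediate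
8 | ethyl (2S,3S)-2-[4-(benzyloxy)phenyl]-3-[3,5-bis(benzyloxy)phenyl]-4-oxo-2,3,4,7-tetrahydro-1-benzofuran-6-carboxylate | CCOC(=O)C1=CC(=O)C2=C(C1)O[C@H](c1ccc(OCc3ccccc3)cc1)[C@H]2c1cc(OCc2ccccc2)cc(OCc2ccccc2)c1 | intermediate
9 | ethyl (2S,3S)-2-[4-(benzyloxy)phenyl]-3-[3,5-bis(benzyloxy)phenyl]-4-hydroxy-2,3-dihydro-1-benzofuran-6-carboxylate | CCOC(=O)c1cc(O)c2c(c1)O[C@H](c1ccc(OCc3ccccc3)cc1)[C@H]2c1cc(OCc2ccccc2)cc(OCc2ccccc2)c1 | intermediate
10 | (2S,3S)-2-[4-(benzyloxy)phenyl]-3-[3,5-bis(benzyloxy)phenyl]-6-(hydroxymethyl)-2,3-dihydro-1-benzofuran-4-ol | OCc1cc(O)c2c(c1)O[C@H](c1ccc(OCc3ccccc3)cc1)[C@H]2c1cc(OCc2ccccc2)cc(OCc2ccccc2)c1 | intermediate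
11 | (2S,3S)-2-[4-(benzyloxy)phenyl]-3-[3,5-bis(benzyloxy)phenyl]-4-hydroxy-2,3-dihydro-1-benzofuran-6-carbaldehyde | O=Cc1cc(O)c2c(c1)O[C@H](c1ccc(OCc3ccccc3)cc1)[C@H]2c1cc(OCc2ccccc2)cc(OCc2ccccc2)c1 | intermediate
12 | (2S,3S)-3-(3,5-dihydroxyphenyl)-4-hydroxy-2-(4-hydroxyphenyl)-2,3-dihydro-1-benzofuran-6-carbaldehyde | O=Cc1cc(O)c2c(c1)O[C@H](c1ccc(O)cc1)[C@H]2c1cc(O)cc(O)c1 | target

## Step count and least certain steps

Total: 7 steps. Longest linear sequence: 6 steps (3 → 4 → 5 → 9 → 10 → 11 → 12; the branch from 1 through 2 is equally long).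

Step 3 (key step, proposed new method). The most likely failure is poor facial selectivity in the C3–C3a bond formation, because a carbenoid with two identical carbonyl flanks gives the ligand pocket little to differentiate. The second is slow capture of the encumbered carbenoid by a 1,2-disubstituted alkene, which would let attack on the 3,5-dialkoxyaryl ring, carbonyl-ylide formation with the ester, or dimerisation take over.
- Fallback (known chemistry), setting out from 3 and 2 and returning at 5: Mn(OAc)3·2H2O (2.2 equiv) in AcOH at 60 °C oxidises the enol of 3 to an α-dicarbonyl radical, which adds to the alkene carbon of 2 bearing the 3,5-bis(benzyloxy)phenyl group.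
- The 4-benzyloxybenzylic radical is oxidised by a second equivalent of trivalent manganese and closed by the enol oxygen. This known oxidative dihydrofuran annulation should give racemic trans ethyl 2-[4-(benzyloxy)phenyl]-3-[3,5-bis(benzyloxy)phenyl]-4-oxo-2,3,4,5,6,7-hexahydro-1-benzofuran-6-carboxylate F1.
- Preparative chromatography on a chiral stationary phase (supercritical CO2, amylose tris(3,5-dimethylphenylcarbamate)) would then separate the (2S,3S) series, whose C6 epimers are pooled; this material is 5.

Step 4. The most likely failure is over-oxidation of the newly formed electron-rich phenol by the selenium(oxygen) by-products, or incomplete syn-elimination from the diastereomer in which selenium and C6–H are trans.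
- Fallback, from 5 directly to 9: catalytic aerobic dehydrogenation with Pd(OCOCF3)2 (5 mol %), 2-(dimethylamino)pyridine, TsOH and O2 (1 atm) in DMSO at 80 °C.
- This is a different mechanism (enolate of divalent palladium, β-hydride elimination, reoxidation by O2) and a known way from cyclohexenones to phenols. It passes through 8 and makes no compound outside the compound list (entry F0).

Step 7. The most likely failure is ionisation of the benzylic C2–O1 bond by the Lewis acid, leading to ring opening, erosion of the trans relationship or capture of the cation by the scavenger; the aldehyde may also be engaged by the boron halide. The fallback is a late protecting-group exchange without any Lewis acid, setting out from 9 and returning at 12: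
- Hydrogenolysis (H2 1 atm, Pd/C, EtOAc/EtOH, 23 °C, stopped after three equivalents) at the ester stage, where no aldehyde is present, should give ethyl (2S,3S)-3-(3,5-dihydroxyphenyl)-4-hydroxy-2-(4-hydroxyphenyl)-2,3-dihydro-1-benzofuran-6-carboxylate F2.
- Silylation (TBSCl, imidazole, DMF) gives ethyl (2S,3S)-4-[(tert-butyldimethylsilyl)oxy]-3-{3,5-bis[(tert-butyldimethylsilyl)oxy]phenyl}-2-{4-[(tert-butyldimethylsilyl)oxy]phenyl}-2,3-dihydro-1-benzofuran-6-carboxylate F3.
- i-Bu2AlH reduction gives [(2S,3S)-4-[(tert-butyldimethylsilyl)oxy]-3-{3,5-bis[(tert-butyldimethylsilyl)oxy]phenyl}-2-{4-[(tert-butyldimethylsilyl)oxy]phenyl}-2,3-dihydro-1-benzofuran-6-yl]methanol F4.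
- MnO2 oxidation gives (2S,3S)-4-[(tert-butyldimethylsilyl)oxy]-3-{3,5-bis[(tert-butyldimethylsilyl)oxy]phenyl}-2-{4-[(tert-butyldimethylsilyl)oxy]phenyl}-2,3-dihydro-1-benzofuran-6-carbaldehyde F5.
- KHF2 in MeOH at 23 °C then removes the four aryl silyl ethers under nearly neutral conditions to give 12.

Step 6. The most likely failure is oxidation of the free C4 phenol on the manganese oxide surface, or a sluggish heterogeneous reaction of the polar phenolic alcohol.
- Fallback that avoids any oxidation, setting out from 9 and returning at 11 (it replaces steps 5 and 6): MeNH(OMe)·HCl and i-PrMgCl in THF at −20 → 0 °C convert the ester into (2S,3S)-2-[4-(benzyloxy)phenyl]-3-[3,5-bis(benzyloxy)phenyl]-4-hydroxy-N-methoxy-N-methyl-2,3-dihydro-1-benzofuran-6-carboxamide F6.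
- i-Bu2AlH in THF at −78 °C then reduces F6 through the stable chelated adduct to the aldehyde 11.

## Further compounds

F1 | step 3 | racemic trans ethyl 2-[4-(benzyloxy)phenyl]-3-[3,5-bis(benzyloxy)phenyl]-4-oxo-2,3,4,5,6,7-hexahydro-1-benzofuran-6-carboxylate, (2S,3S) and (2R,3R) enantiomers in equal parts, both C6 epimers | CCOC(=O)C1CC(=O)C2=C(C1)O[C@H](c1ccc(OCc3ccccc3)cc1)[C@H]2c1cc(OCc2ccccc2)cc(OCc2ccccc2)c1.CCOC(=O)C1CC(=O)C2=C(C1)O[C@@H](c1ccc(OCc3ccccc3)cc1)[C@@H]2c1cc(OCc2ccccc2)cc(OCc2ccccc2)c1
F0 | step 4 | none | none
F2 | step 7 | ethyl (2S,3S)-3-(3,5-dihydroxyphenyl)-4-hydroxy-2-(4-hydroxyphenyl)-2,3-dihydro-1-benzofuran-6-carboxylate | CCOC(=O)c1cc(O)c2c(c1)O[C@H](c1ccc(O)cc1)[C@H]2c1cc(O)cc(O)c1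
F3 | step 7 | ethyl (2S,3S)-4-[(tert-butyldimethylsilyl)oxy]-3-{3,5-bis[(tert-butyldimethylsilyl)oxy]phenyl}-2-{4-[(tert-butyldimethylsilyl)oxy]phenyl}-2,3-dihydro-1-benzofuran-6-carboxylate | CCOC(=O)c1cc(O[Si](C)(C)C(C)(C)C)c2c(c1)O[C@H](c1ccc(O[Si](C)(C)C(C)(C)C)cc1)[C@H]2c1cc(O[Si](C)(C)C(C)(C)C)cc(O[Si](C)(C)C(C)(C)C)c1
F4 | step 7 | [(2S,3S)-4-[(tert-butyldimethylsilyl)oxy]-3-{3,5-bis[(tert-butyldimethylsilyl)oxy]phenyl}-2-{4-[(tert-butyldimethylsilyl)oxy]phenyl}-2,3-dihydro-1-benzofuran-6-yl]methanol | OCc1cc(O[Si](C)(C)C(C)(C)C)c2c(c1)O[C@H](c1ccc(O[Si](C)(C)C(C)(C)C)cc1)[C@H]2c1cc(O[Si](C)(C)C(C)(C)C)cc(O[Si](C)(C)C(C)(C)C)c1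
F5 | step 7 | (2S,3S)-4-[(tert-butyldimethylsilyl)oxy]-3-{3,5-bis[(tert-butyldimethylsilyl)oxy]phenyl}-2-{4-[(tert-butyldimethylsilyl)oxy]phenyl}-2,3-dihydro-1-benzofuran-6-carbaldehyde | O=Cc1cc(O[Si](C)(C)C(C)(C)C)c2c(c1)O[C@H](c1ccc(O[Si](C)(C)C(C)(C)C)cc1)[C@H]2c1cc(O[Si](C)(C)C(C)(C)C)cc(O[Si](C)(C)C(C)(C)C)c1
F6 | step 6 | (2S,3S)-2-[4-(benzyloxy)phenyl]-3-[3,5-bis(benzyloxy)phenyl]-4-hydroxy-N-methoxy-N-methyl-2,3-dihydro-1-benzofuran-6-carboxamide | CON(C)C(=O)c1cc(O)c2c(c1)O[C@H](c1ccc(OCc3ccccc3)cc1)[C@H]2c1cc(OCc2ccccc2)cc(OCc2ccccc2)c1
A1 | alternative 1 | methyl (2S,3S)-2-[4-(benzyloxy)phenyl]-3-[3,5-bis(benzyloxy)phenyl]-4-hydroxy-2,3-dihydrobenzofuran-6-carboxylate | COC(=O)c1cc(O)c2c(c1)O[C@H](c1ccc(OCc3ccccc3)cc1)[C@H]2c1cc(OCc2ccccc2)cc(OCc2ccccc2)c1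
A2 | alternative 1 | methyl 4-{[3,5-bis(benzyloxy)phenyl](4-methylbenzenesulfonyl)methyl}-3,5-dihydroxybenzoate (racemic at the sulfonyl-bearing carbon) | COC(=O)c1cc(O)c(C(c2cc(OCc3ccccc3)cc(OCc3ccccc3)c2)S(=O)(=O)c2ccc(C)cc2)c(O)c1
A3 | alternative 1 | (2S,5S)-1-{[4-(benzyloxy)phenyl]methyl}-2,5-dimethylthiolan-1-ium tetrafluoroborate | C[C@H]1CC[C@H](C)[S+]1Cc1ccc(OCc2ccccc2)cc1.F[B-](F)(F)F
A4 | alternative 2 | methyl (2S,3S)-4-(benzyloxy)-2-[4-(benzyloxy)phenyl]-6-[(triisopropylsilyloxy)methyl]-2,3-dihydrobenzofuran-3-carboxylate | CC(C)[Si](C(C)C)(C(C)C)OCc1cc(OCc3ccccc3)c2c(c1)O[C@H](c1ccc(OCc3ccccc3)cc1)[C@H]2C(=O)OC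
A5 | alternative 2 | (2S)-5-(benzyloxy)-2-[4-(benzyloxy)phenyl]-7-{[tri(propan-2-yl)silyl]oxymethyl}-2,3-dihydro-4H-chromen-4-one | CC(C)[Si](C(C)C)(C(C)C)OCc1cc(OCc2ccccc2)c2C(=O)C[C@@H](c3ccc(OCc4ccccc4)cc3)Oc2c1
A6 | alternative 3 | (2S,3S)-4-(benzyloxy)-3-[3,5-bis(benzyloxy)phenyl]-6-(dimethoxymethyl)-2-[4-(triflyloxy)phenyl]-2,3-dihydrobenzofuran | COC(OC)c1cc(OCc3ccccc3)c2c(c1)O[C@H](c1ccc(OS(=O)(=O)C(F)(F)F)cc1)[C@H]2c1cc(OCc2ccccc2)cc(OCc2ccccc2)c1
A7 | alternative 3 | 3-(benzyloxy)-5-(dimethoxymethyl)-2-(trimethylsilyl)phenyl trifluoromethanesulfonate | COC(OC)c1cc(OCc2ccccc2)c([Si](C)(C)C)c(OS(=O)(=O)C(F)(F)F)c1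
A8 | alternative 3 | 4-[(2R,3R)-3-[3,5-bis(benzyloxy)phenyl]oxiran-2-yl]phenyl trifluoromethanesulfonate | O=S(=O)(Oc1ccc(cc1)[C@H]1O[C@@H]1c1cc(OCc2ccccc2)cc(OCc2ccccc2)c1)C(F)(F)F
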